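**Conventions and assumptions.** Atom numbers are those of the target throughout (ring C1–C6, chain C1'–C17'), also in the cyclopentene intermediates, where C6 is the exocyclic acyl carbon. TBS = tert-butyldimethylsilyl. Compounds 1, 5 and 9 are taken as commercial. The (S,S)-Co(salen) catalyst is assumed to hydrolyse the (R)-epoxide, as usual for terminal alkyl epoxides; if the sense were opposite for this substrate, the antipodal catalyst would be used.

## Analysis of the target

The target 14 is a cyclohex-2-en-1-one: C1 ketone, C2=C3 olefin, C4 secondary allylic carbinol, C5 methylene, and C6 a tertiary carbinol carrying the 2-hydroxyheptadec-10(Z)-enyl chain. The configuration is (4S,6R,2'S), so the two ring hydroxyls are cis and the chain is trans to the C4 hydroxyl. C2' is insulated from the ring by C1'H2 and cannot be relayed reliably from the ring stereocentres. The sensitive groups are the γ-hydroxy enone (two dehydrations lead to a phenol), the tertiary α-ketol C6(OH)–C1(=O), and the Z-olefin C10'=C11', which excludes hydrogenation, ozonolysis and peracids and complicates metathesis. The hard part is the fully substituted, oxygenated C6 next to the carbonyl with a fixed 1,3-relationship to C4, in a ring without symmetry. The feature that the route exploits is that C6(OH)–C1(=O) is an acyloin whose carbonyl carbon C1 is also vinylic (C2=C3). Moving the C5–C6 bond back to C1 contracts the ring to a 1-acyl-4-oxycyclopent-2-en-1-ol, the adduct of an acyl anion and a 4-hydroxycyclopentenone. The C2'–C17' segment is the carbon chain of palmitoleyl alcohol 1, with the Z-olefin already in place.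

## Retrosynthetic reasoning

**14 ⇐ 13.** Only the two silyl ethers at C4–O and C2'–O are removed. Ketone 13 has no α-hydrogen (C6 quaternary, C2 vinylic), so a buffered fluoride source should be tolerated.

**13 ⇐ 12 (C5–C6 cut, C5–C1 restored).** This is the α-ketol retron. Cutting here turns the six-membered ring with its quaternary carbinol into the cyclopentenyl ketone 12, in which C6 is a plain acyl carbon and the only ring stereocentres are C4 and the carbinol C1. The forward shift has to move C5 and not C2, and has to deliver C5 to one face of the C6 carbonyl. The first is helped by the enone conjugation that only the C5 shift creates. The second is arranged by a chelate between the C1 oxygen and the C6 carbonyl oxygen, which turns the C1 configuration into the C6 configuration.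

**12 ⇐ 11 ⇐ 8 + 9 (C1–C6 cut).** The tertiary ketol is the adduct of an acyl anion equivalent and enone 9. Compound 9 brings C4 as a bought stereocentre, and its silyloxy group should direct the nucleophile to the opposite face, which sets C1. A dithiane is chosen because the same carbon can first be joined to the chain and then be metalated a second time, as 10, for the addition to 9.

**8 ⇐ 5 + 4 (C6–C1' cut).** Lithiation of 1,3-dithiane 5 gives 6, which opens the terminal epoxide 4 at C1' and forms the C6–C1' bond. The alkoxide 7 is silylated in the same flask, so that the C2' oxygen leaves the step protected and the dithiane carbon still carries the hydrogen needed for the second metalation.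

**4 ⇐ 3 ⇐ 2 ⇐ 1.** The C2' stereocentre is set by a catalytic kinetic resolution of the racemic epoxide 3. C1' is added as a methylene unit to aldehyde 2, obtained by oxidising 1.

## Alternatives that were turned down

**Alternative 1: (textbook) oxygenation of C6 on a preformed cyclohexenone.** The disconnections are C6–O and C6–C1'. Forward, (S)-4-(tert-butyldimethylsilyloxy)cyclohex-2-en-1-one A1 would be alkylated at C6 to give A2, and the key step would be oxidation of the cross-conjugated enolate of A2 with a Davis oxaziridine. It was turned down for these reasons: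
- The only control element is the C4 silyloxy group, 1,3 to C6. The oxidant should approach the flattened enolate anti to it, which gives the trans-4,6 relationship, the epimer of what is needed.
- Alkylating an α'-enolate with an unactivated, β-oxygenated electrophile derived from 4 is poor. The alternative is an aldol/dehydration/reduction detour.
- The γ-silyloxy dienolate can eliminate towards a phenol.
- A1 itself costs several steps, and peracid (Rubottom) variants are excluded by the Z-olefin.

**Alternative 2: ring-closing metathesis at C2=C3.** The acyclic divinyl ketol A3 would be closed with a ruthenium carbene. The key step would form the least demanding bond of the ring and set no stereocentre. The whole stereochemical burden would move to an acyclic quaternary carbinol, to be set by 1,3-induction from two secondary carbinols that each need their own asymmetric step. The carbene can also engage the C10'=C11' olefin (chain scission, Z/E scrambling). The sequence would be clearly longer than the one chosen.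

**Alternative 3: hydroxylative dearomatisation.** Phenol A4 (from 4 and a 4-methoxyphenol derivative) would be oxidised at the alkyl-bearing ortho carbon to the ortho-quinol A5, followed by enol ether hydrolysis and reduction of the C4 ketone. It was turned down for these reasons:
- C6 would be created on a flat arene with only the remote, freely rotating C2' carbinol as a control element.
- Attack at the methoxy-bearing para carbon (quinone monoketal) competes.
- Ortho-quinols of type A5 dimerise readily by [4+2] cycloaddition.
- λ5-Iodane oxidants would also oxidise the free C2' alcohol.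
- The later reduction of an ene-dione would need a third selectivity (C4 over C1, cis to C6–OH).

Key step: step 7

## Steps

Step 1
Reactants: 1 (Z)-hexadec-9-en-1-ol
Product: 2 (Z)-hexadec-9-enal
Conditions: TEMPO (10 mol%), PhI(OAc)2, CH2Cl2, rt
Reagents that add atoms: none
Why: Oxoammonium-catalysed oxidation of a primary alcohol stops at the aldehyde and does not touch the Z-olefin.

Step 2
Reactants: 2 (Z)-hexadec-9-enal
Product: 3 rac-2-[(8Z)-pentadec-8-en-1-yl]oxirane
Conditions: Me3S+ I−, KOt-Bu, DMSO/THF, 0 °C → rt (aldehyde added to the preformed ylide)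
Reagents that add atoms: trimethylsulfonium iodide C[S+](C)C.[I-]
Why: Corey–Chaykovsky methylene transfer adds C1' and closes the terminal epoxide; the product is racemic at C2'.

Step 3
Reactants: 3 rac-2-[(8Z)-pentadec-8-en-1-yl]oxirane
Product: 4 (S)-2-[(8Z)-pentadec-8-en-1-yl]oxirane
Conditions: (S,S)-(salen)Co(III)OAc (0.5 mol%), H2O (0.55 equiv), THF, 0 °C → rt
Reagents that add atoms: none
Why: Jacobsen hydrolytic kinetic resolution; the catalyst should hydrolyse the (R)-epoxide to the diol and leave the (S)-epoxide, so C2' is set by catalysis.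

Step 4
Reactants: 5 1,3-dithiane; 4 (S)-2-[(8Z)-pentadec-8-en-1-yl]oxirane
Product: 8 2-[(2S,10Z)-2-(tert-butyldimethylsilyloxy)heptadec-10-en-1-yl]-1,3-dithiane, via 2-lithio-1,3-dithiane 6 (not isolated), via lithium alkoxide 7 (not isolated)
Conditions: 5 (1.05 equiv), n-BuLi, THF, −30 °C, 2 h; 4, −30 → 0 °C; then TBSOTf (1.2 equiv), −78 → 0 °C; aq. NaHCO3
Reagents that add atoms: tert-butyldimethylsilyl trifluoromethanesulfonate CC(C)(C)[Si](C)(C)OS(=O)(=O)C(F)(F)F
Why: Corey–Seebach alkylation: SN2 opening at the terminal epoxide carbon by the lithiated dithiane forms C6–C1' and leaves C2' untouched; the lithium alkoxide is then O-silylated in the same flask by the silyl triflate, a standard trapping of alkoxides.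

Step 5
Reactants: 8 2-[(2S,10Z)-2-(tert-butyldimethylsilyloxy)heptadec-10-en-1-yl]-1,3-dithiane; 9 (S)-4-(tert-butyldimethylsilyloxy)cyclopent-2-en-1-one
Product: 11 (1R,4S)-4-(tert-butyldimethylsilyloxy)-1-{2-[(2S,10Z)-2-(tert-butyldimethylsilyloxy)heptadec-10-en-1-yl]-1,3-dithian-2-yl}cyclopent-2-en-1-ol, via lithiated dithiane 10 (not isolated)
Conditions: n-BuLi, THF, −25 °C, 3 h; then 9, −78 °C; aq. NH4Cl
Reagents that add atoms: none
Why: Corey–Seebach acyl anion 1,2-addition; in HMPA-free THF the contact ion pair should add to the carbonyl and not in conjugate fashion, and the bulky carbanion should enter anti to the C4 silyloxy group, so that the new C1–OH is cis to C4–OTBS (1R).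

Step 6
Reactants: 11 (1R,4S)-4-(tert-butyldimethylsilyloxy)-1-{2-[(2S,10Z)-2-(tert-butyldimethylsilyloxy)heptadec-10-en-1-yl]-1,3-dithian-2-yl}cyclopent-2-en-1-ol
Product: 12 (3S,11Z)-3-(tert-butyldimethylsilyloxy)-1-[(1R,4S)-4-(tert-butyldimethylsilyloxy)-1-hydroxycyclopent-2-en-1-yl]octadec-11-en-1-one
Conditions: PhI(OCOCF3)2, NaHCO3, MeCN/H2O (9:1), 0 °C
Reagents that add atoms: water O
Why: Oxidative dithioacetal hydrolysis with a hypervalent iodine reagent is fast at sulfur and should leave the silyl ethers and the isolated Z-olefin alone; the bicarbonate buffer protects the tertiary allylic carbinol.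

Step 7
Reactants: 12 (3S,11Z)-3-(tert-butyldimethylsilyloxy)-1-[(1R,4S)-4-(tert-butyldimethylsilyloxy)-1-hydroxycyclopent-2-en-1-yl]octadec-11-en-1-one
Product: 13 (4S,6R)-4-(tert-butyldimethylsilyloxy)-6-[(2S,10Z)-2-(tert-butyldimethylsilyloxy)heptadec-10-en-1-yl]-6-hydroxycyclohex-2-en-1-one
Conditions: Al(Ot-Bu)3 (1.2 equiv), toluene, 25 → 70 °C; aq. Rochelle salt
Reagents that add atoms: none
Why: α-Ketol (acyloin) rearrangement with ring expansion, the reaction type known from the D-homoannulation of 17α-hydroxy-20-keto steroids and from 1-acylcycloalkanol to 2-hydroxycycloalkanone expansions. Alkoxide exchange puts aluminium on the C1 oxygen and the same metal binds the C6 ketone oxygen, so the O–C1–C6=O unit is held syn-periplanar in a five-membered chelate with C5 and C2 on opposite faces of the C6 carbonyl. As C1–O becomes C1=O, the C1–C5 σ-bond shifts suprafacially to C6; the six-membered ring therefore arises by a 1,2-shift (one-carbon enlargement of the cyclopentene), not by a cyclisation, and the migrating C5 is an achiral CH2. The only new stereocentre, C6, is fixed by the C1 carbinol configuration of 12 (itself relayed from C4 of 9): within the chelate C5 can reach only the carbonyl face on its own side, which should place the new C6–OH on the face where the C1–OH was, cis to C4–OTBS, giving (6R). The first selectivity needed is C5 over C2 migration: the C5 shift leaves the vinyl group on the carbon that becomes the ketone, so enone conjugation builds up in the transition state and makes 13 the thermodynamic sink, whereas a C2 shift would give an unconjugated β,γ-enone that can revert. The second is reaction through the chelated and not the open, dipole-opposed rotamer, which the oxophilic, non-nucleophilic and non-reducing Al(III) alkoxide in a non-polar solvent should secure. The product ketone has no α-hydrogen and the reverse shift is uphill, so C6 should not equilibrate once formed.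

Step 8
Reactants: 13 (4S,6R)-4-(tert-butyldimethylsilyloxy)-6-[(2S,10Z)-2-(tert-butyldimethylsilyloxy)heptadec-10-en-1-yl]-6-hydroxycyclohex-2-en-1-one
Product: 14 (4S,6R)-4,6-dihydroxy-6-[(2S,10Z)-2-hydroxyheptadec-10-en-1-yl]cyclohex-2-en-1-one
Conditions: HF·pyridine, pyridine/THF, 0 °C → rt
Reagents that add atoms: none
Why: Buffered fluoride cleaves both secondary silyl ethers without the basicity of ammonium fluorides, which could trigger elimination or an acyloin shift; no stereocentre is touched.

## Compound list

1 | (Z)-hexadec-9-en-1-ol (palmitoleyl alcohol) | CCCCCC/C=C\CCCCCCCCO | starting material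
2 | (Z)-hexadec-9-enal | CCCCCC/C=C\CCCCCCCC=O | intermediate
3 | rac-2-[(8Z)-pentadec-8-en-1-yl]oxirane | CCCCCC/C=C\CCCCCCCC1CO1 | intermediate
4 | (S)-2-[(8Z)-pentadec-8-en-1-yl]oxirane | CCCCCC/C=C\CCCCCCC[C@H]1CO1 | intermediate
5 | 1,3-dithiane | C1CSCSC1 | starting material
6 | (1,3-dithian-2-yl)lithium | [Li]C1SCCCS1 | intermediate (not isolated)
7 | lithium (2S,10Z)-1-(1,3-dithian-2-yl)heptadec-10-en-2-olate | CCCCCC/C=C\CCCCCCC[C@H](O[Li])CC1SCCCS1 | intermediate (not isolated)
8 | 2-[(2S,10Z)-2-(tert-butyldimethylsilyloxy)heptadec-10-en-1-yl]-1,3-dithiane | CCCCCC/C=C\CCCCCCC[C@H](O[Si](C)(C)C(C)(C)C)CC1SCCCS1 | intermediate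
9 | (S)-4-(tert-butyldimethylsilyloxy)cyclopent-2-en-1-one | O=C1C=C[C@@H](O[Si](C)(C)C(C)(C)C)C1 | starting material
10 | {2-[(2S,10Z)-2-(tert-butyldimethylsilyloxy)heptadec-10-en-1-yl]-1,3-dithian-2-yl}lithium | CCCCCC/C=C\CCCCCCC[C@H](O[Si](C)(C)C(C)(C)C)CC1([Li])SCCCS1 | intermediate (not isolated)
11 | (1R,4S)-4-(tert-butyldimethylsilyloxy)-1-{2-[(2S,10Z)-2-(tert-butyldimethylsilyloxy)heptadec-10-en-1-yl]-1,3-dithian-2-yl}cyclopent-2-en-1-ol | O[C@@]1(C2(C[C@@H](O[Si](C)(C)C(C)(C)C)CCCCCCC/C=C\CCCCCC)SCCCS2)C=C[C@@H](O[Si](C)(C)C(C)(C)C)C1 | intermediate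
12 | (3S,11Z)-3-(tert-butyldimethylsilyloxy)-1-[(1R,4S)-4-(tert-butyldimethylsilyloxy)-1-hydroxycyclopent-2-en-1-yl]octadec-11-en-1-one | O[C@@]1(C(=O)C[C@@H](O[Si](C)(C)C(C)(C)C)CCCCCCC/C=C\CCCCCC)C=C[C@@H](O[Si](C)(C)C(C)(C)C)C1 | intermediate
13 | (4S,6R)-4-(tert-butyldimethylsilyloxy)-6-[(2S,10Z)-2-(tert-butyldimethylsilyloxy)heptadec-10-en-1-yl]-6-hydroxycyclohex-2-en-1-one | CCCCCC/C=C\CCCCCCC[C@H](O[Si](C)(C)C(C)(C)C)C[C@@]1(O)C[C@H](O[Si](C)(C)C(C)(C)C)C=CC1=O | intermediate
14 | (4S,6R)-4,6-dihydroxy-6-[(2S,10Z)-2-hydroxyheptadec-10-en-1-yl]cyclohex-2-en-1-one | CCCCCC/C=C\CCCCCCC[C@H](O)C[C@@]1(O)C[C@H](O)C=CC1=O | target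

## Step count and risk

Total step count: 8. Longest linear sequence: 8 steps (1 → 14; 5 and 9 enter at steps 4 and 5).

**Step 7 (key step).** The most likely failures are:
- migration through the open rotamer, which would erode the C6 configuration;
- a competing shift of the vinylic carbon C2, whose product could lose the C4 silyloxy group and aromatise;
- base-induced β-elimination of the C2' silyloxy group of 12 before the shift.

Fallback, from 8 back to 13: close the ring by an intramolecular crossed benzoin reaction instead.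
- The lithio derivative 10 of 8 (generated in THF/HMPA) would open (R)-2-[2-(1,3-dioxolan-2-yl)ethyl]oxirane F1, obtainable by epoxidation of the corresponding terminal alkene and hydrolytic kinetic resolution. This would give (2R)-4-(1,3-dioxolan-2-yl)-1-{2-[(2S,10Z)-2-(tert-butyldimethylsilyloxy)heptadec-10-en-1-yl]-1,3-dithian-2-yl}butan-2-ol F2.
- Silylation (TBSOTf, 2,6-lutidine) would give the bis-silyl ether F3.
- Unmasking of both carbonyl groups (PhI(OCOCF3)2 in aqueous MeCN, then dilute acid) would give (4R,8S,16Z)-4,8-bis(tert-butyldimethylsilyloxy)-6-oxotricos-16-enal F4.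
- A chiral aminoindanol-derived triazolium precatalyst with a weak amine base would join C1 to C6 and give (2R,4R)-4-(tert-butyldimethylsilyloxy)-2-hydroxy-2-[(2S,10Z)-2-(tert-butyldimethylsilyloxy)heptadec-10-en-1-yl]cyclohexan-1-one F5, with the catalyst enantiomer chosen for the C6 configuration.
- This ketone has α-hydrogens only at C2, so IBX dehydrogenation (IBX·4-methoxypyridine N-oxide, DMSO) would introduce C2=C3 and give 13.

**Step 5.** The hindered, basic carbanion may enolise the enone with loss of silanolate, may add in conjugate fashion, or may discriminate the faces poorly, since the stereocentre is 1,3 to the carbonyl. Fallback, from 9 and 2 back to 12; it also takes the thioketal hydrolysis of step 6 out of the route: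
- 1-Ethoxyvinyllithium (ethyl vinyl ether, t-BuLi, THF, −78 °C) would add to 9, and the alkoxide would be trapped with Me3SiCl to give (1R,4S)-4-(tert-butyldimethylsilyloxy)-1-(1-ethoxyethenyl)-1-(trimethylsilyloxy)cyclopent-2-ene F6.
- Brief treatment with dilute oxalic acid would give the methyl ketone 1-[(1R,4S)-4-(tert-butyldimethylsilyloxy)-1-(trimethylsilyloxy)cyclopent-2-en-1-yl]ethan-1-one F7.
- A diisopinocampheylboron aldol reaction with 2 (the enantiomer of the boron chloride chosen for the 3S product, Et3N) would give (3S,11Z)-1-[(1R,4S)-4-(tert-butyldimethylsilyloxy)-1-(trimethylsilyloxy)cyclopent-2-en-1-yl]-3-hydroxyoctadec-11-en-1-one F8.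
- Silylation (TBSOTf, 2,6-lutidine) would give the tris-silyl ether F9, and mild acidic methanolysis (PPTS, MeOH, 0 °C) of the tertiary trimethylsilyl ether would give 12.

**Step 8.** Two hindered secondary silyl ethers may need forcing conditions, under which the γ-hydroxy enone could dehydrate towards phenolic material, or the cleavage may stay incomplete. Fallback, from 12 back to 14: reverse the order. The silyl ethers of 12 would be removed first (HF·pyridine), where no enone is present, to give (3S,11Z)-1-[(1R,4S)-1,4-dihydroxycyclopent-2-en-1-yl]-3-hydroxyoctadec-11-en-1-one F10. The chelation-controlled ring expansion would then be run as the last step on F10 and give 14 directly.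

**Step 4.** Silylation of the aggregated lithium alkoxide 7 may stay incomplete, or residual 6 may consume the silyl triflate by C-silylation, so that free carbinol and silyl ether are obtained side by side. Fallback, from 4 back to 8: deliver the silyl group intramolecularly instead of from an external silylating agent. 2-(tert-Butyldimethylsilyl)-1,3-dithiane F11 would be lithiated (t-BuLi, Et2O, −78 → −45 °C) to [2-(tert-butyldimethylsilyl)-1,3-dithian-2-yl]lithium F12, which would open 4 to lithium (2S,10Z)-1-[2-(tert-butyldimethylsilyl)-1,3-dithian-2-yl]heptadec-10-en-2-olate F13. Addition of HMPA in THF would trigger a 1,4-Brook shift of silicon from carbon to the C2' oxygen, which gives carbanion 10, and protonation on work-up (aq. NH4Cl) would give 8.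

## Further compounds

F1 | step 7 | (R)-2-[2-(1,3-dioxolan-2-yl)ethyl]oxirane | C1O[C@@H]1CCC2OCCO2
F2 | step 7 | (2R)-4-(1,3-dioxolan-2-yl)-1-{2-[(2S,10Z)-2-(tert-butyldimethylsilyloxy)heptadec-10-en-1-yl]-1,3-dithian-2-yl}butan-2-ol | CCCCCC/C=C\CCCCCCC[C@H](O[Si](C)(C)C(C)(C)C)CC1(C[C@H](O)CCC2OCCO2)SCCCS1
F3 | step 7 | tert-butyldimethylsilyl ether of F2 at the C4 oxygen | CCCCCC/C=C\CCCCCCC[C@H](O[Si](C)(C)C(C)(C)C)CC1(C[C@H](O[Si](C)(C)C(C)(C)C)CCC2OCCO2)SCCCS1
F4 | step 7 | (4R,8S,16Z)-4,8-bis(tert-butyldimethylsilyloxy)-6-oxotricos-16-enal | CCCCCC/C=C\CCCCCCC[C@H](O[Si](C)(C)C(C)(C)C)CC(=O)C[C@H](O[Si](C)(C)C(C)(C)C)CCC=O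
F5 | step 7 | (2R,4R)-4-(tert-butyldimethylsilyloxy)-2-hydroxy-2-[(2S,10Z)-2-(tert-butyldimethylsilyloxy)heptadec-10-en-1-yl]cyclohexan-1-one | CCCCCC/C=C\CCCCCCC[C@H](O[Si](C)(C)C(C)(C)C)C[C@@]1(O)C[C@H](O[Si](C)(C)C(C)(C)C)CCC1=O
F6 | step 5 | (1R,4S)-4-(tert-butyldimethylsilyloxy)-1-(1-ethoxyethenyl)-1-(trimethylsilyloxy)cyclopent-2-ene | C=C(OCC)[C@]1(O[Si](C)(C)C)C=C[C@@H](O[Si](C)(C)C(C)(C)C)C1
F7 | step 5 | 1-[(1R,4S)-4-(tert-butyldimethylsilyloxy)-1-(trimethylsilyloxy)cyclopent-2-en-1-yl]ethan-1-one | CC(=O)[C@]1(O[Si](C)(C)C)C=C[C@@H](O[Si](C)(C)C(C)(C)C)C1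
F8 | step 5 | (3S,11Z)-1-[(1R,4S)-4-(tert-butyldimethylsilyloxy)-1-(trimethylsilyloxy)cyclopent-2-en-1-yl]-3-hydroxyoctadec-11-en-1-one | CCCCCC/C=C\CCCCCCC[C@H](O)CC(=O)[C@]1(O[Si](C)(C)C)C=C[C@@H](O[Si](C)(C)C(C)(C)C)C1
F9 | step 5 | (3S,11Z)-3-(tert-butyldimethylsilyloxy)-1-[(1R,4S)-4-(tert-butyldimethylsilyloxy)-1-(trimethylsilyloxy)cyclopent-2-en-1-yl]octadec-11-en-1-one | CCCCCC/C=C\CCCCCCC[C@H](O[Si](C)(C)C(C)(C)C)CC(=O)[C@]1(O[Si](C)(C)C)C=C[C@@H](O[Si](C)(C)C(C)(C)C)C1
F10 | step 8 | (3S,11Z)-1-[(1R,4S)-1,4-dihydroxycyclopent-2-en-1-yl]-3-hydroxyoctadec-11-en-1-one | CCCCCC/C=C\CCCCCCC[C@H](O)CC(=O)[C@]1(O)C=C[C@@H](O)C1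
F11 | step 4 | 2-(tert-butyldimethylsilyl)-1,3-dithiane | CC(C)(C)[Si](C)(C)C1SCCCS1
F12 | step 4 | [2-(tert-butyldimethylsilyl)-1,3-dithian-2-yl]lithium | CC(C)(C)[Si](C)(C)C1([Li])SCCCS1
F13 | step 4 | lithium (2S,10Z)-1-[2-(tert-butyldimethylsilyl)-1,3-dithian-2-yl]heptadec-10-en-2-olate | CCCCCC/C=C\CCCCCCC[C@H](O[Li])CC1(SCCCS1)[Si](C)(C)C(C)(C)C
A1 | alternative 1 | (S)-4-(tert-butyldimethylsilyloxy)cyclohex-2-en-1-one | O=C1C=C[C@@H](O[Si](C)(C)C(C)(C)C)CC1
A2 | alternative 1 | (4S)-4-(tert-butyldimethylsilyloxy)-6-[(2S,10Z)-2-(tert-butyldimethylsilyloxy)heptadec-10-en-1-yl]cyclohex-2-en-1-one (C6 epimers) | CCCCCC/C=C\CCCCCCC[C@H](O[Si](C)(C)C(C)(C)C)CC1C[C@H](O[Si](C)(C)C(C)(C)C)C=CC1=O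
A3 | alternative 2 | (4R,6S)-6-(tert-butyldimethylsilyloxy)-4-hydroxy-4-[(2S,10Z)-2-(tert-butyldimethylsilyloxy)heptadec-10-en-1-yl]octa-1,7-dien-3-one | CCCCCC/C=C\CCCCCCC[C@H](O[Si](C)(C)C(C)(C)C)C[C@@](O)(C[C@H](O[Si](C)(C)C(C)(C)C)C=C)C(=O)C=C
A4 | alternative 3 | 2-[(2S,10Z)-2-hydroxyheptadec-10-en-1-yl]-4-methoxyphenol | CCCCCC/C=C\CCCCCCC[C@H](O)Cc1cc(OC)ccc1O
A5 | alternative 3 | (6R)-6-hydroxy-6-[(2S,10Z)-2-hydroxyheptadec-10-en-1-yl]-4-methoxycyclohexa-2,4-dien-1-one | CCCCCC/C=C\CCCCCCC[C@H](O)C[C@@]1(O)C=C(OC)C=CC1=O
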